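**Plan**
The tether carbons are numbered C1–C14, with C1 and C14 each bonded to a benzene ring. Retrosynthetically the four phenols are masked as methyl ethers and the C7–C8 bond is raised to an alkyne. The C6–C7 and C8–C9 bonds are then cut, so that C7 and C8 come from acetylene and both arms from one 6-arylhexyl bromide; last, the aryl–C1 bond of that bromide is cut to a 3,5-dimethoxyphenyl Grignard reagent and 1,6-dibromohexane.
The feature that allows this is the symmetry of the tetradecane chain about its central C7–C8 bond: one bromide supplies both C1–C6 and C9–C14 with their 3,5-dioxygenated rings, and a two-carbon unit supplies C7 and C8.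
Forward order: aryl–C1 bond by copper-catalysed Grignard coupling, then the chain is joined by two successive acetylide alkylations in one flask, then hydrogenation of C7≡C8, then cleavage of the four methyl ethers. No ring is formed; both benzene rings are bought.
Stereochemistry: none to set; the target is achiral, with no stereocentre and no double-bond geometry.

Key step: step 2

Remark on the chemistry: acetylene is assumed to be taken from a cylinder and freed of acetone (−78 °C trap, then a concentrated H2SO4 wash) before it is dissolved in THF.

**Route**

Step 1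
Reactants: 1 1-bromo-3,5-dimethoxybenzene; 2 1,6-dibromohexane (fourfold excess)
Product: 4 1-(6-bromohexyl)-3,5-dimethoxybenzene, via arylmagnesium bromide 3 (not isolated)
Conditions: Mg, cat. I2, THF, reflux; then added slowly to 2 (4 equiv), Li2CuCl4 (3 mol%), THF, −10 °C → rt
Reagents that add atoms: none
Why: Copper-catalysed cross-coupling of an aryl Grignard reagent with a primary alkyl bromide (Kochi coupling with Li2CuCl4) is well established, and slow addition of the Grignard reagent to a fourfold excess of the dibromide should hold the second substitution to 1,6-diarylhexane down, the surplus dibromide being removed by distillation.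

Step 2
Reactants: 4 1-(6-bromohexyl)-3,5-dimethoxybenzene (two equivalents, added in two portions); 5 acetylene
Product: 9 1,14-bis(3,5-dimethoxyphenyl)tetradec-7-yne, via lithium acetylide 6 (not isolated), via terminal alkyne 7 (not isolated), via lithium alkynide 8 (not isolated)
Conditions: 5 (excess, satd in THF), n-BuLi (1.1 equiv), −78 °C; 4 (1.0 equiv), DMPU, −78 °C → rt; Ar sparge; n-BuLi (1.0 equiv), −78 °C; 4 (1.0 equiv), −78 °C → rt
Reagents that add atoms: none
Why: n-BuLi deprotonates acetylene, held in excess at −78 °C, to monolithium acetylide 6, which displaces bromide from the primary carbon of 4 by an SN2 reaction once DMPU is added and the mixture warms, forming the C6–C7 bond and the terminal alkyne 7; after the surplus acetylene is swept out with argon, a second equivalent of n-BuLi converts 7 into alkynide 8, and the second portion of 4 is displaced in the same way to form the C8–C9 bond. The closest known reaction type is the alkylation of lithium acetylides with primary alkyl bromides in THF with a dipolar cosolvent, including the one-flask preparation of symmetrical dialkylacetylenes from acetylene. No ring is closed and no stereocentre is created. The step needs substitution to win over E2 elimination and alkyne deprotonation to win over lithiation of the ring carbon between the two methoxy groups; the unbranched primary bromide, the cosolvent, addition of n-BuLi at −78 °C and no more than one equivalent of base per acidic alkyne hydrogen should secure both. The excess of acetylene in the first stage suppresses disproportionation of 6 to Li2C2, and any 7 left over differs enough in size from 9 to be separated and recycled.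

Step 3
Reactants: 9 1,14-bis(3,5-dimethoxyphenyl)tetradec-7-yne
Product: 10 1,14-bis(3,5-dimethoxyphenyl)tetradecane
Conditions: H2 (1 atm), 10% Pd/C, EtOAc, rt
Reagents that add atoms: none
Why: Heterogeneous catalytic hydrogenation of an unhindered internal alkyne should run through to the alkane under these conditions, while the aryl methyl ethers and the benzene rings, which carry no benzylic heteroatom, should stay untouched.

Step 4
Reactants: 10 1,14-bis(3,5-dimethoxyphenyl)tetradecane
Product: 11 bisnorstriatol
Conditions: BBr3 (8 equiv), CH2Cl2, −78 °C → rt; then H2O, 0 °C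
Reagents that add atoms: none
Why: Lewis acid-mediated O-demethylation of aryl methyl ethers with BBr3 (bromide attack on the methyl group of the boron-complexed ether, then hydrolysis of the aryl borates) is the standard way to free 5-alkylresorcinols, and the saturated chain of 10 offers nothing else that reacts.

**Compound list**
1 | 1-bromo-3,5-dimethoxybenzene | COc1cc(Br)cc(OC)c1 | starting material
2 | 1,6-dibromohexane | BrCCCCCCBr | starting material
3 | 3,5-dimethoxyphenylmagnesium bromide | COc1cc([Mg]Br)cc(OC)c1 | intermediate
4 | 1-(6-bromohexyl)-3,5-dimethoxybenzene | COc1cc(CCCCCCBr)cc(OC)c1 | intermediate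
5 | acetylene | C#C | starting material
6 | lithium acetylide (monolithium) | [Li]C#C | intermediate
7 | 8-(3,5-dimethoxyphenyl)oct-1-yne | COc1cc(CCCCCCC#C)cc(OC)c1 | intermediate
8 | lithium 8-(3,5-dimethoxyphenyl)oct-1-yn-1-ide | COc1cc(CCCCCCC#C[Li])cc(OC)c1 | intermediate
9 | 1,14-bis(3,5-dimethoxyphenyl)tetradec-7-yne | COc1cc(OC)cc(CCCCCCC#CCCCCCCc2cc(OC)cc(OC)c2)c1 | intermediate
10 | 1,14-bis(3,5-dimethoxyphenyl)tetradecane | COc1cc(OC)cc(CCCCCCCCCCCCCCc2cc(OC)cc(OC)c2)c1 | intermediate
11 | bisnorstriatol, 5,5'-(tetradecane-1,14-diyl)bis(benzene-1,3-diol) | Oc1cc(O)cc(CCCCCCCCCCCCCCc2cc(O)cc(O)c2)c1 | target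

**Count**
Total steps: 4. Longest linear sequence: 4 steps (1 → 4 → 9 → 10 → 11).

**Steps most likely to fail**

Step 2. The second alkylation may stall after the first, monolithium acetylide may be lost by disproportionation on warming, and E2 elimination of the bromide may compete. The fallback sets out from 4 and returns at 9, and it builds the C7≡C8 triple bond by metathesis. Compound 4 would be alkylated with 1-propynyllithium (commercial, or from propyne and n-BuLi) in THF/DMPU to give 1,3-dimethoxy-5-(non-7-yn-1-yl)benzene F1. Alkyne homometathesis of F1 with the molybdenum alkylidyne Mo(≡CC6H4OMe-4)(OSiPh3)3 in toluene at rt, with 5 Å molecular sieves to take up the but-2-yne released, should then give 9.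

Step 1. The Grignard reagent may substitute both ends of the dibromide, or may homocouple to the biaryl. The fallback sets out from 1 and returns at 4, and it builds the aryl–C1 bond by palladium catalysis. Sonogashira coupling of 1 with hex-5-yn-1-ol (PdCl2(PPh3)2, CuI, Et3N, 70 °C) should give 6-(3,5-dimethoxyphenyl)hex-5-yn-1-ol F2. Hydrogenation (H2, 10% Pd/C, EtOAc) should give 6-(3,5-dimethoxyphenyl)hexan-1-ol F3, and Appel bromination (CBr4, PPh3, CH2Cl2, 0 °C) should give 4.

Step 4. Cleavage of the four methyl ethers may stop short, and the polar tetraphenol may be lost or darkened during hydrolysis of its borate esters. The fallback sets out from 2 and 5 and returns at 11; it carries the phenols as benzyl ethers so that no Lewis-acid dealkylation is needed. Commercial 5-bromobenzene-1,3-diol would be benzylated (BnBr, K2CO3, DMF) to 1,3-bis(benzyloxy)-5-bromobenzene F4. Its Grignard reagent, 3,5-bis(benzyloxy)phenylmagnesium bromide F5, would be coupled with excess 2 under Li2CuCl4 catalysis to give 1,3-bis(benzyloxy)-5-(6-bromohexyl)benzene F6. F6 would take the place of 4 in the twofold alkylation of 5, passing through 6, the terminal alkyne 1,3-bis(benzyloxy)-5-(oct-7-yn-1-yl)benzene F7 and its lithium salt, lithium 8-[3,5-bis(benzyloxy)phenyl]oct-1-yn-1-ide F8, to give 1,14-bis[3,5-bis(benzyloxy)phenyl]tetradec-7-yne F9. Hydrogenation of F9 over 10% Pd/C in EtOAc/EtOH should saturate the alkyne and hydrogenolyse all four benzyl ethers in one operation, giving 11 directly.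

**Further compounds**
F1 | step 2 | 1,3-dimethoxy-5-(non-7-yn-1-yl)benzene | COc1cc(CCCCCCC#CC)cc(OC)c1
F2 | step 1 | 6-(3,5-dimethoxyphenyl)hex-5-yn-1-ol | COc1cc(C#CCCCCO)cc(OC)c1
F3 | step 1 | 6-(3,5-dimethoxyphenyl)hexan-1-ol | COc1cc(CCCCCCO)cc(OC)c1
F4 | step 4 | 1,3-bis(benzyloxy)-5-bromobenzene | Brc1cc(OCc2ccccc2)cc(OCc2ccccc2)c1
F5 | step 4 | 3,5-bis(benzyloxy)phenylmagnesium bromide | Br[Mg]c1cc(OCc2ccccc2)cc(OCc2ccccc2)c1
F6 | step 4 | 1,3-bis(benzyloxy)-5-(6-bromohexyl)benzene | BrCCCCCCc1cc(OCc2ccccc2)cc(OCc2ccccc2)c1
F7 | step 4 | 1,3-bis(benzyloxy)-5-(oct-7-yn-1-yl)benzene | C#CCCCCCCc1cc(OCc2ccccc2)cc(OCc2ccccc2)c1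
F8 | step 4 | lithium 8-[3,5-bis(benzyloxy)phenyl]oct-1-yn-1-ide | [Li]C#CCCCCCCc1cc(OCc2ccccc2)cc(OCc2ccccc2)c1
F9 | step 4 | 1,14-bis[3,5-bis(benzyloxy)phenyl]tetradec-7-yne | C(c1ccccc1)Oc1cc(OCc2ccccc2)cc(CCCCCCC#CCCCCCCc2cc(OCc3ccccc3)cc(OCc3ccccc3)c2)c1
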